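## The problem

Euchrestaflavanone A (16) is a (2S)-flavanone. A phloroglucinol-derived ring A and a 4-hydroxyphenyl ring B are joined through the dihydropyranone ring C (O1–C2–C3–C4–C4a–C8a), and prenyl (3-methylbut-2-en-1-yl) groups sit at C8 and C3'. C2 is the only stereocenter, so nothing in the molecule can relay it; it has to come from a catalyst, a chiral-pool flavanone or a resolution. Once set it is fragile, because base (and more slowly acid) opens ring C by retro-oxa-Michael reaction to the 2'-hydroxychalcone and racemises it, so C2 should be created late and see no base afterwards. The prenyl groups must be placed with positional control (C8 and not C6 on ring A, ortho to O4' on ring B). They exclude hydrogenation and hydrogenolysis, and each lies next to a phenol onto which it cyclises under strong acid or electrophilic halogen. The three phenols therefore need masking groups that survive organometallic steps and leave under mild acid, which points to methoxymethyl (MOM) ethers rather than methyl or benzyl ethers. The feature that opens the molecule is the C4 carbonyl carbon lying between C4a and C3, with O1 bridging C8a and C2: ring C is an ortho-iodophenol (iodine at C4a, hydroxyl at C8a), one molecule of CO (C4) and a terminal arylalkyne (C3, C2 and ring B) in disguise. In ring A the oxygen that becomes O1 is the one flanked by the iodine-bearing and the prenyl-bearing carbons, so if it is the only free hydroxyl, ring closure can only give the 8-prenyl pattern.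

## Retrosynthesis

**16 from 15.** The three O–CH2 bonds of the MOM acetals are cut last, giving (2S)-5,7,4'-tris(methoxymethoxy)-8,3'-diprenylflavanone (15). MOM ethers are preferred to methyl or benzyl ethers because their removal needs neither a hard Lewis acid nor hydrogen, both of which the prenyl groups would not tolerate. The forward step must be acidic methanolysis mild and short enough to leave the alkenes and C2 alone.

**15 from 14.** The C2–H bond (with the C3–H bond) is removed, which erases the only stereocenter and leads to the flat, achiral flavone 14. Cutting O1–C2 instead would demand an asymmetric and reversible oxa-Michael closure, which is itself the racemisation path. Cutting the C2–aryl bond would demand a separately made prenylated chromone. The forward step is a 1,4-hydride addition that must select one face of C2, spare two isolated trisubstituted alkenes and stop at the ketone. A chiral copper hydride catalyst is the known answer for chromone-type enones.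

**14 from 5, 10 and 11.** Three bonds of ring C are cut at once: C4a–C4, C3–C4 and O1–C2. This gives 2-iodo-3,5-bis(methoxymethoxy)-6-prenylphenol (5), 4-ethynyl-1-(methoxymethoxy)-2-prenylbenzene (10) and carbon monoxide (11). The stepwise neighbours of this cut start from a ring A aryl ketone and build ring C by condensation. They need the same differentiation of the two ortho oxygens and deliver the C4 carbon already attached, so they gain nothing in ring A and lose the convergence. Here three achiral pieces, two of them of similar size, carry all the carbon and oxygen atoms of 14, with both prenyl groups already in place. The forward reaction must let CO insertion outrun direct aryl–alkyne coupling and must close the six-membered rather than the five-membered ring. The single free hydroxyl of 5 decides the 8-prenyl pattern.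

**5 from 1 and 2 by way of 4 and 3.** The C–I bond of 5 is cut first, to 3,5-bis(methoxymethoxy)-2-prenylphenol (4). The iodine must enter ortho to the free hydroxyl, and a wrongly placed iodine would give an isomer with no ortho hydroxyl, which cannot annulate. The two acetal O–C bonds of 4 are cut next, to 2-prenylphloroglucinol (3). The remote hydroxyl and either of the two equivalent hydroxyls beside the prenyl group give the same bis-ether, so the forward step only has to stop at two. Finally the aryl–CH2 bond of 3 is cut to phloroglucinol (1) and prenyl bromide (2). All three ring positions of 1 are equivalent, so the position of the prenyl group is not an issue.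

**10 from 6 and 2 by way of 8 and 7.** The alkyne carbon of 10 is cut off, leading to 4-(methoxymethoxy)-3-prenylbenzaldehyde (8); a one-carbon diazophosphonate homologation is asked of the forward step. Removal of the MOM group gives 4-hydroxy-3-prenylbenzaldehyde (7). Cutting its aryl–CH2 bond gives 4-hydroxybenzaldehyde (6) and prenyl bromide (2). The formyl group occupies the para position, so C-alkylation can only occur ortho.

## Roads not taken

**Alternative 1:** Both aryl–CH2 bonds of the prenyl groups are cut, which leads back to (2S)-naringenin A1 in the form of its 7-O-acetyl-5-O-prenyl-4'-O-(1,1-dimethylallyl) ether A2.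
- Forward key step: heating A2 with Eu(fod)3 would move the 5-O-prenyl group to C6 by a Claisen shift and on to C8 by a Cope shift, and the tertiary 4'-ether to C3' by a single Claisen shift. The product is 7-O-acetyl euchrestaflavanone A, A3, one acetate cleavage from 16.
- Merits: C2 comes from the chiral pool with no asymmetric step, and both C–C bonds form in one operation under sigmatropic control.
- Weak points: A2 requires three different groups on three phenols, including alkylation of the chelated, poorly nucleophilic 5-hydroxyl and a tertiary allyl ether that is acid-labile. The ring A migration can stop at C6 after the first shift. A flavanone heated with a Lewis acid is exposed to ring opening and loss of configuration at C2. The configurational purity of A1 must be secured first.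
- Comparison: in supply of the stereocenter this road is better. The chosen plan sets against it the certainty of both prenyl positions, which are fixed by symmetry and by the single free hydroxyl before ring C exists, its convergence, and a stereocenter that is created only after all heating and base.

**Alternative 2:** The C2–C3 bond is cut, leading to diazoketone A4, a ring A diazomethyl ketone whose ortho oxygen carries the ring B benzyl group.
- Forward key step: a dirhodium tetracarboxylate such as Rh2(OAc)4, or a chiral congener, would generate the carbene, which inserts into a benzylic O–CH2 hydrogen, closes ring C and sets C2, giving the tris-silyl ether A5.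
- Merits: ring closure and stereocenter in one catalytic step, with the chance of catalyst control at C2.
- Weak points: the ether oxygen lies in a 1,5 relationship to the carbene carbon, so oxonium ylide formation followed by a 1,2-benzyl shift (Stevens pathway), which would contract the ring to five members, is expected to compete strongly with a six-membered C–H insertion. Two electron-rich trisubstituted alkenes invite cyclopropanation. Carbenes carrying only one acceptor group are the least selective class. The diazoketone must be made from a hindered 2,4,6-trioxygenated benzoic acid.
- Comparison: this road is shorter on paper between ring closure and stereocenter, a point where the chosen plan spends a separate reduction step. Every bond-forming event of the chosen plan, however, belongs to a reaction class known on closely related substrates, and none of its chemoselectivity questions involves the prenyl alkenes.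

**Alternative 3:** Ring A is cut at C4a–C5, leading to keto ester A6, a (2S)-2-aryl-2,3-dihydropyran-4-one carrying a prenylated β-keto ester chain at C8a.
- Forward key step: DBU or Mg(OMe)2 would deprotonate C8; the vinylogous carbon C4a attacks the ester and enolisation aromatises ring A to give the 4'-O-MOM ether A7.
- Merits: no protecting groups and no halogenation on ring A, a biomimetic ring construction, and a stereocenter that could be set early by an asymmetric hetero-Diels–Alder reaction.
- Weak points: A6 is a long, sensitive polycarbonyl chain with the prenyl group on an acidic methine. Cyclisation through oxygen (lactonisation) competes with the desired C-acylation. The base needed for the key step acts on a 2-aryl-dihydropyranone, whose enolate can open by β-elimination of O1 and scramble C2.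
- Comparison: in protecting-group economy on ring A this road is better. The chosen plan sets against it cheap aromatic starting materials, a key step with no stereocenter at risk, and fewer steps to the cyclisation precursor.

Key step: step 7

Assumption: (S)-DTBM-SEGPHOS is written in step 8 on the premise that it delivers hydride to the face of C2 that gives the 2S flavanone; if a model flavone shows the opposite sense, the (R)-ligand is used with no other change.

## Route

Prenyl = 3-methylbut-2-en-1-yl; MOM = methoxymethyl.

**Step 1**
Reactants: 1 phloroglucinol (benzene-1,3,5-triol); 2 prenyl bromide (1-bromo-3-methylbut-2-ene)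
Product: 3 2-prenylphloroglucinol [2-(3-methylbut-2-en-1-yl)benzene-1,3,5-triol]
Conditions: 1 (3 equiv), 2 (1 equiv), DBU (1.1 equiv), THF, 0 °C → rt
Reagents that add atoms: none
Why: C-alkylation of the ambident phloroglucinol anion (Friedel–Crafts-type phenoxide C-prenylation); the three ring positions are equivalent, so only the degree of alkylation needs control, and excess triol, removable with water, suppresses diprenylation.

**Step 2**
Reactants: 3 2-prenylphloroglucinol
Product: 4 3,5-bis(methoxymethoxy)-2-prenylphenol
Conditions: MOMCl (2.1 equiv), i-Pr2NEt (2.5 equiv), CH2Cl2, −10 → 0 °C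
Reagents that add atoms: chloromethyl methyl ether (MOMCl), COCCl
Why: Controlled O-alkylation to the MOM acetals; the unhindered remote hydroxyl should react first, the two hydroxyls beside the prenyl group are equivalent so the second MOM gives 4 whichever one it takes, and the third alkylation is the slowest; mono- and tris-ethers differ enough in polarity to be separated and recycled.

**Step 3**
Reactants: 4 3,5-bis(methoxymethoxy)-2-prenylphenol
Product: 5 2-iodo-3,5-bis(methoxymethoxy)-6-prenylphenol
Conditions: NIS (1.0 equiv), CH2Cl2, −78 → −20 °C, dark
Reagents that add atoms: N-iodosuccinimide (NIS), O=C1CCC(=O)N1I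
Why: Electrophilic aromatic iodination directed ortho by the free phenol, which in CH2Cl2 hydrogen-bonds the reagent and delivers iodine to the carbon flanked by OH and one OMOM, whereas the para carbon is shielded by two OMOM groups; one equivalent at low temperature limits iodo-etherification of the prenyl alkene; an isomer iodinated para to the hydroxyl would have no ortho hydroxyl and could not close ring C in step 7.

**Step 4**
Reactants: 6 4-hydroxybenzaldehyde; 2 prenyl bromide
Product: 7 4-hydroxy-3-prenylbenzaldehyde
Conditions: KOH (10% aq, 1.1 equiv), 2 (1 equiv), rt
Reagents that add atoms: none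
Why: Ortho C-prenylation of a phenoxide in water, where hydrogen bonding to the phenoxide oxygen diverts part of the alkylation to carbon; the para position carries the formyl group, so only the two equivalent ortho carbons are open, and the O-prenyl ether and dialkylated material are removed by chromatography.

**Step 5**
Reactants: 7 4-hydroxy-3-prenylbenzaldehyde
Product: 8 4-(methoxymethoxy)-3-prenylbenzaldehyde
Conditions: MOMCl (1.3 equiv), i-Pr2NEt (2 equiv), CH2Cl2, 0 °C → rt
Reagents that add atoms: chloromethyl methyl ether (MOMCl), COCCl
Why: O-Alkylation of the phenol to the MOM acetal; aldehyde and prenyl alkene are inert to the hindered amine and the chloride.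

**Step 6**
Reactants: 8 4-(methoxymethoxy)-3-prenylbenzaldehyde
Product: 10 4-ethynyl-1-(methoxymethoxy)-2-prenylbenzene, via diazoalkene 9 (not isolated)
Conditions: dimethyl (1-diazo-2-oxopropyl)phosphonate (1.3 equiv), K2CO3 (2 equiv), MeOH, 0 °C → rt
Reagents that add atoms: dimethyl (1-diazo-2-oxopropyl)phosphonate (Ohira–Bestmann reagent), CC(=O)C(=[N+]=[N-])P(=O)(OC)OC
Why: Seyferth–Gilbert homologation in its Ohira–Bestmann form: methanolysis of the reagent gives the diazomethylphosphonate anion, Horner–Wadsworth–Emmons-type olefination of 8 gives diazoalkene 9, and loss of N2 with 1,2-hydrogen shift gives the terminal alkyne; the carbonate base leaves MOM ether and prenyl group untouched.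

**Step 7**
Reactants: 5 2-iodo-3,5-bis(methoxymethoxy)-6-prenylphenol; 10 4-ethynyl-1-(methoxymethoxy)-2-prenylbenzene; 11 carbon monoxide
Product: 14 5,7,4'-tris(methoxymethoxy)-8,3'-diprenylflavone, via ynone 12 (not isolated), via enaminone 13 (not isolated)
Conditions: PdCl2(PPh3)2 (5 mol %), Et2NH (solvent), CO (20 atm), 120 °C, autoclave
Reagents that add atoms: none
Why: PdCl2(PPh3)2 is reduced in the flask by CO and amine to zerovalent palladium, which inserts into the C4a–I bond of 5; CO then inserts to give an aroylpalladium iodide, and coupling with the amine-deprotonated alkyne 10 followed by reductive elimination releases ynone 12, forming C4a–C4 and C3–C4. Diethylamine adds reversibly to the ynone to give enaminone 13, and the neighbouring phenol attacks the amine-bearing carbon and expels the amine (addition–elimination), forming O1–C2 and flavone 14. The closest known reaction type is the palladium-catalysed carbonylative Sonogashira coupling of 2-iodophenols with terminal arylalkynes in diethylamine, with closure to the flavone in the same flask. Ring C closes in the 6-endo mode (6-endo-dig counted on 12, addition–elimination at the β-carbon of 13); no stereocenter is formed, and C2 is left to step 8. CO insertion must beat direct aryl–alkyne coupling, which is secured by CO pressure, the absence of copper salts and the electron-rich aryl group, which migrates readily to CO. Six-membered closure must beat five-membered closure to an aurone, which is secured by the secondary amine, because in 13 the only electrophilic carbon is C2. The prenyl position is secured by the substrate: the hydroxyl between C–I and C–prenyl is the only free one and the 5- and 7-oxygens are MOM ethers, so closure can only give the 8-prenyl flavone. MOM ethers, prenyl alkenes and aryl ethers are inert to amine, CO and zerovalent palladium at this temperature.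

**Step 8**
Reactants: 14 5,7,4'-tris(methoxymethoxy)-8,3'-diprenylflavone
Product: 15 (2S)-5,7,4'-tris(methoxymethoxy)-8,3'-diprenylflavanone
Conditions: Cu(OAc)2·H2O (5 mol %), (S)-DTBM-SEGPHOS (5.5 mol %), (EtO)2MeSiH (3 equiv), t-BuOH (2 equiv), toluene, 0 °C → rt
Reagents that add atoms: none
Why: Copper hydride asymmetric conjugate reduction of a chromone-type enone: the bisphosphine-ligated CuH formed from Cu(OAc)2 and silane transfers hydride to C2, the copper enolate is protonated at C3 by t-BuOH, and the silane regenerates CuH; the C2-symmetric ligand distinguishes the two faces of the flat flavone and sets C2 as S under catalyst control; isolated trisubstituted alkenes and MOM ethers do not react with CuH, and the hindered, electron-rich C4 ketone should resist 1,2-reduction.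

**Step 9**
Reactants: 15 (2S)-5,7,4'-tris(methoxymethoxy)-8,3'-diprenylflavanone
Product: 16 euchrestaflavanone A [(2S)-5,7,4'-trihydroxy-8,3'-diprenylflavanone]
Conditions: HCl (3 M aq)/MeOH 1:4, 45 °C, Ar, short reaction time
Reagents that add atoms: none
Why: Acid-catalysed methanolysis of the three aryl MOM acetals (acetal exchange to dimethoxymethane), the usual unmasking of prenylated flavonoids; the conditions are kept mild and brief so that neither prenyl group adds to its neighbouring phenol and ring C does not open, which leaves the S configuration at C2 intact.

## Compound list

1 | phloroglucinol (benzene-1,3,5-triol) | Oc1cc(O)cc(O)c1 | starting material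
2 | prenyl bromide (1-bromo-3-methylbut-2-ene) | CC(C)=CCBr | starting material
3 | 2-prenylphloroglucinol [2-(3-methylbut-2-en-1-yl)benzene-1,3,5-triol] | CC(C)=CCc1c(O)cc(O)cc1O | intermediate
4 | 3,5-bis(methoxymethoxy)-2-prenylphenol | CC(C)=CCc1c(O)cc(OCOC)cc1OCOC | intermediate
5 | 2-iodo-3,5-bis(methoxymethoxy)-6-prenylphenol | CC(C)=CCc1c(O)c(I)c(OCOC)cc1OCOC | intermediate
6 | 4-hydroxybenzaldehyde | O=Cc1ccc(O)cc1 | starting material
7 | 4-hydroxy-3-prenylbenzaldehyde | CC(C)=CCc1cc(C=O)ccc1O | intermediate
8 | 4-(methoxymethoxy)-3-prenylbenzaldehyde | CC(C)=CCc1cc(C=O)ccc1OCOC | intermediate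
9 | 4-(2-diazoethenyl)-1-(methoxymethoxy)-2-prenylbenzene (diazoalkene, not isolated) | CC(C)=CCc1cc(C=C=[N+]=[N-])ccc1OCOC | intermediate
10 | 4-ethynyl-1-(methoxymethoxy)-2-prenylbenzene | C#Cc1ccc(OCOC)c(CC=C(C)C)c1 | intermediate
11 | carbon monoxide | [C-]#[O+] | starting material
12 | 1-[2-hydroxy-4,6-bis(methoxymethoxy)-3-prenylphenyl]-3-[4-(methoxymethoxy)-3-prenylphenyl]prop-2-yn-1-one (ynone, not isolated) | CC(C)=CCc1cc(C#CC(=O)c2c(O)c(CC=C(C)C)c(OCOC)cc2OCOC)ccc1OCOC | intermediate
13 | 3-(diethylamino)-1-[2-hydroxy-4,6-bis(methoxymethoxy)-3-prenylphenyl]-3-[4-(methoxymethoxy)-3-prenylphenyl]prop-2-en-1-one (enaminone, alkene geometry not defined, not isolated) | CCN(CC)C(=CC(=O)c1c(O)c(CC=C(C)C)c(OCOC)cc1OCOC)c1ccc(OCOC)c(CC=C(C)C)c1 | intermediate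
14 | 5,7,4'-tris(methoxymethoxy)-8,3'-diprenylflavone | CC(C)=CCc1cc(-c2cc(=O)c3c(OCOC)cc(OCOC)c(CC=C(C)C)c3o2)ccc1OCOC | intermediate
15 | (2S)-5,7,4'-tris(methoxymethoxy)-8,3'-diprenylflavanone | CC(C)=CCc1cc([C@@H]2CC(=O)c3c(OCOC)cc(OCOC)c(CC=C(C)C)c3O2)ccc1OCOC | intermediate
16 | euchrestaflavanone A [(2S)-5,7,4'-trihydroxy-8,3'-diprenylflavanone] | CC(C)=CCc1cc([C@@H]2CC(=O)c3c(O)cc(O)c(CC=C(C)C)c3O2)ccc1O | target

## Step count and risks

Total step count: 9 (steps 1–3 for the ring A iodophenol, steps 4–6 for the ring B alkyne, steps 7–9 after the union).
Longest linear sequence: 6 steps (1, 2, 3, 7, 8, 9; the branch 4, 5, 6, 7, 8, 9 is equally long).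

Least certain steps:

**Step 7 (key step).** The aroylpalladium intermediate may be diverted before it meets the alkyne. The possible diversions are coupling without CO (leading on to benzofuran-type closure) and capture by diethylamine (aminocarbonylation). Both are made more likely by slow oxidative addition into an electron-rich aryl iodide with two ortho substituents. Five-membered closure can also intervene if the amine adduct forms too slowly.

Fallback, from 10 and 5, returning at 14: the carbonyl carbon is brought in as a carbamoyl chloride instead of CO. Alkyne 10 is deprotonated with n-BuLi (THF, −78 °C) and acylated with N-methoxy-N-methylcarbamoyl chloride to give N-methoxy-N-methyl-3-[4-(methoxymethoxy)-3-prenylphenyl]prop-2-ynamide F1. Iodophenol 5 is converted into its magnesium phenoxide with MeMgCl and then into the arylmagnesium species by iodine–magnesium exchange with i-PrMgCl·LiCl (THF, −20 °C). This adds to F1 (Weinreb ketone synthesis) and gives ynone 12 on work-up, now isolated. Et2NH in EtOH at rt then closes 12 by way of 13 to flavone 14.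

**Step 3.** Positional control may be lost (iodination para to the hydroxyl, between the two MOM ethers), the prenyl alkene may undergo iodo-etherification with the adjacent hydroxyl, and over-iodination is possible; all three stem from the very electron-rich ring and the free phenol next to an alkene.

Fallback, from 4, returning at 5: directed ortho-metalation replaces electrophilic substitution. Phenol 4 is carbamoylated (NaH, ClCONEt2, THF) to 3,5-bis(methoxymethoxy)-2-prenylphenyl N,N-diethylcarbamate F2. Lithiation with s-BuLi/TMEDA (THF, −78 °C) at the ring carbon flanked by carbamate and OMOM, then quenching with I2, gives 2-iodo-3,5-bis(methoxymethoxy)-6-prenylphenyl N,N-diethylcarbamate F3. Reductive cleavage of the carbamate with Cp2Zr(H)Cl (THF, rt), which tolerates aryl iodides, releases 5. The alkyllithium base and low temperature are chosen to favour ring over benzylic deprotonation.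

**Step 8.** Hydride transfer to a β-aryl, electron-rich and hindered chromone may be slow, face selectivity may be eroded, the C4 ketone may be reduced further, and the copper enolate may open by β-elimination of O1 before it is protonated.

Fallback, from 14, returning at 15: conjugate reduction with LiBH(s-Bu)3 (THF, −78 °C) gives racemic 5,7,4'-tris(methoxymethoxy)-8,3'-diprenylflavanone F4. This is resolved by preparative chromatography on a polysaccharide-carbamate chiral stationary phase into 15 and its antipode (2R)-5,7,4'-tris(methoxymethoxy)-8,3'-diprenylflavanone F5, which is set aside.

**Step 2.** Discrimination among the three hydroxyls may be incomplete, giving under- and over-alkylation and protection of both hydroxyls beside the prenyl group, because MOMCl is small and reactive.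

Fallback, from 1, returning at 4 (replaces steps 1 and 2): phloroglucinol 1 is first converted with MOMCl/i-Pr2NEt into 3,5-bis(methoxymethoxy)phenol F6, where only the number of ether groups has to be controlled. Allylic etherification catalysed by Pd(PPh3)4 with tert-butyl 2-methylbut-3-en-2-yl carbonate (THF, rt) gives 1,3-bis(methoxymethoxy)-5-[(2-methylbut-3-en-2-yl)oxy]benzene F7. Aromatic Claisen rearrangement (Eu(fod)3 cat., toluene, 60–80 °C) moves the tertiary allyl group to either of the two equivalent ortho carbons with allylic transposition and gives 4 as the only possible ortho product.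

## Further compounds

F1 | step 7 | N-methoxy-N-methyl-3-[4-(methoxymethoxy)-3-prenylphenyl]prop-2-ynamide | CON(C)C(=O)C#Cc1ccc(OCOC)c(CC=C(C)C)c1
F2 | step 3 | 3,5-bis(methoxymethoxy)-2-prenylphenyl N,N-diethylcarbamate | CCN(CC)C(=O)Oc1cc(OCOC)cc(OCOC)c1CC=C(C)C
F3 | step 3 | 2-iodo-3,5-bis(methoxymethoxy)-6-prenylphenyl N,N-diethylcarbamate | CCN(CC)C(=O)Oc1c(I)c(OCOC)cc(OCOC)c1CC=C(C)C
F4 | step 8 | racemic 5,7,4'-tris(methoxymethoxy)-8,3'-diprenylflavanone | CC(C)=CCc1cc(C2CC(=O)c3c(OCOC)cc(OCOC)c(CC=C(C)C)c3O2)ccc1OCOC
F5 | step 8 | (2R)-5,7,4'-tris(methoxymethoxy)-8,3'-diprenylflavanone | CC(C)=CCc1cc([C@H]2CC(=O)c3c(OCOC)cc(OCOC)c(CC=C(C)C)c3O2)ccc1OCOC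
F6 | step 2 | 3,5-bis(methoxymethoxy)phenol | COCOc1cc(O)cc(OCOC)c1
F7 | step 2 | 1,3-bis(methoxymethoxy)-5-[(2-methylbut-3-en-2-yl)oxy]benzene | C=CC(C)(C)Oc1cc(OCOC)cc(OCOC)c1
A1 | alternative 1 | (2S)-naringenin | O=C1C[C@@H](c2ccc(O)cc2)Oc2cc(O)cc(O)c21
A2 | alternative 1 | (2S)-7-O-acetyl-5-O-prenyl-4'-O-(1,1-dimethylallyl)naringenin | C=CC(C)(C)Oc1ccc([C@@H]2CC(=O)c3c(OCC=C(C)C)cc(OC(C)=O)cc3O2)cc1
A3 | alternative 1 | (2S)-7-O-acetyl euchrestaflavanone A | CC(C)=CCc1cc([C@@H]2CC(=O)c3c(O)cc(OC(C)=O)c(CC=C(C)C)c3O2)ccc1O
A4 | alternative 2 | 2-diazo-1-{2-[4-(tert-butyldimethylsilyloxy)-3-prenylbenzyloxy]-4,6-bis(tert-butyldimethylsilyloxy)-3-prenylphenyl}ethan-1-one | [N-]=[N+]=CC(=O)c1c(O[Si](C)(C)C(C)(C)C)cc(O[Si](C)(C)C(C)(C)C)c(CC=C(C)C)c1OCc1ccc(O[Si](C)(C)C(C)(C)C)c(CC=C(C)C)c1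
A5 | alternative 2 | (2S)-5,7,4'-tris-O-(tert-butyldimethylsilyl) euchrestaflavanone A | CC(C)=CCc1cc([C@@H]2CC(=O)c3c(O[Si](C)(C)C(C)(C)C)cc(O[Si](C)(C)C(C)(C)C)c(CC=C(C)C)c3O2)ccc1O[Si](C)(C)C(C)(C)C
A6 | alternative 3 | methyl 4-{(2S)-2-[4-(methoxymethoxy)-3-prenylphenyl]-4-oxo-3,4-dihydro-2H-pyran-6-yl}-7-methyl-3-oxooct-6-enoate (configuration at the prenylated carbon not defined) | COC(=O)CC(=O)C(CC=C(C)C)C1=CC(=O)C[C@@H](c2ccc(OCOC)c(CC=C(C)C)c2)O1
A7 | alternative 3 | (2S)-4'-O-methoxymethyl euchrestaflavanone A | CC(C)=CCc1cc([C@@H]2CC(=O)c3c(O)cc(O)c(CC=C(C)C)c3O2)ccc1OCOC
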